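In a one-step world, as in a step-growth chain with unbalanced ends, substrate meets coupling partner and a single rate constant runs the clock.

| flask | substrate | coupling partner | remark | time |
|---|---|---|---|---|
| birch | 0.34 M | 0.65 M | run made earlier |  |
| maple | 0.25 M | 0.65 M | run made earlier |  |
| midnight | 0.50 M | 0.650 M |  | 15 min |
| dawn | 0.50 M | 1.30 M |  | 15 min |

| run | time / min | single product / % | substrate / % | bis adduct / % |
|---|---|---|---|---|
| birch | 0.333 | 3 | 100 | 1 |
| birch | 1.00 | 3 | 95 | 0 |
| birch | 2.00 | 14 | 89 | 1 |
| birch | 3.00 | 15 | 85 | 0 |
| birch | 4.00 | 20 | 79 | 0 |
| birch | 5.00 | 23 | 71 | 2 |
| maple | 0.417 | 2 | 92 | 0 |
| maple | 0.667 | 2 | 95 | 0 |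
| maple | 1.00 | 5 | 94 | 2 |
| maple | 2.00 | 10 | 88 | 2 |
| maple | 3.00 | 13 | 84 | 0 |
| maple | 5.00 | 25 | 75 | 1 |

(each reading ± 2 percentage points)



1. which of these there is most of at the end, counted by the substrate in it, midnight (single product / substrate / bis adduct)
2. which of these there is most of at the end, counted by the substrate in it, dawn (single product / substrate / bis adduct)
3. how much there is at the end of the one of these that leads, in percent of the substrate charged: midnight
4. how much there is at the end of the one of these that leads, in percent of the substrate charged: dawn

By their last readings, birch had lost 29.0% of its substrate and maple 25.0%, from different charges, so substrate enters at first order. The bench rule is to freeze the partner at its charge (pseudo-first-order). Pooling those two readings and dividing by the 0.65 M of partner gives 0.0969 M⁻¹ min⁻¹, our coupling constant, the fractional loss of substrate per minute per molar of partner. It is a reading with scatter, and first order in partner is assumed, since both runs had the same partner charge.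

Frozen at midnight, where partner stands at 1.30 times the substrate, the constant leaves 38.9% of the substrate. But that conversion spends 47.0% of the partner charged, more than the 15.2% spent in birch, so the freeze stops working here. Letting partner fall one for one with substrate, we reckon 48.6% substrate left at midnight and 21.9% at dawn. We reckon no split of the converted dawn substrate among its products.

The forecast has substrate leading midnight at 51% and single product leading dawn at 67%, judging that “The second step looks slow”.

The flasks give substrate leading midnight at 48.2% and single product leading dawn at 42.4%.

    crystals ⇌ released group, rate k1*(cs1 - [released group]) while solid is left; crystals form when [released group] > cs1 (solubility = 0.350 M, k = 8.50 min⁻¹)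
    single product → decomposed reagent (k = 0.0460 min⁻¹)
    coupling partner + single product → bis adduct + released group (k = 0.0210 M⁻¹ min⁻¹)
    substrate + coupling partner → single product + released group (k = 0.100 M⁻¹ min⁻¹)

The larger partner charge is the main reason for dawn's lead over midnight in single product, a gap of 10 percentage points. Our coupling constant says dawn has converted 78.1% of its substrate. Single product stands at 42.4%, bis adduct at 11.1% and decomposed reagent at 24.8%. That decomposition is part of the shortfall: without it, dawn holds 64.3% single product. In the neighbour with 1.6 M of partner, the constant gives 85.2% converted, and that flask holds 42.9% single product, 15.3% bis adduct and 27.1% decomposed reagent.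

The runs were generated by integration with made-up constants; the scatter is artificial.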